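**Retrosynthetic overview**
1. Late stage: the two sulfate esters, the free C4' phenol and the C5' formyl group are developed from a 2,4,5-trimethoxyphenyl ring (directed lithiation–formylation, oxidative demethylation of the para pair C3'/C6' to the hydroquinone, sulfation, chelation-assisted cleavage of the C4' methyl ether).
2. The C9=C11 double bond comes from dehydration of a benzylic alcohol (from an aryl ketone); the C8 stereocentre comes from α-face hydrogenation of a C7=C8 double bond.
3. Ring B is made in one operation by a cationic [4+2] annulation that forms C5–C6 and C9–C10: ring A enters as 1,3,3-trimethylcyclohexene (C5=C10), and C6–C9, C11 and the aryl ring enter as a (Z)-5-aryl-3-methylpent-2-en-4-ynyl acetate.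
4. Enabling feature: the exocyclic C9=C11 bond carrying the electron-rich aryl ring is the footprint of an arylalkyne. Its carbon C9 can capture the tertiary C10 cation of ring A because the aryl ring stabilises the vinyl cation at C11, and the C4 gem-dimethyl group beside C5 makes this closure trans.
5. Order of rings: the aryl ring and ring A are bought or made as rings; ring B is the only ring formed, in step 5.

Key step: step 5

Remark: the target is drawn as the free bis(hydrogen sulfate); it is carried as its disodium salt and protonated only in the last work-up, and 1, 2 and 5 are taken as commercial. Locants: drimane numbering for the decalin (C4 gem-dimethyl, C5 ring-fusion CH, C8 CHMe, C9 alkylidene carbon, C10 quaternary carbon), C11 for the benzylidene carbon, C1'–C6' for the aryl ring (C1' on C11, oxygens on C3', C4', C6', formyl on C5').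

Step 1
Reactants: 1 1-iodo-2,4,5-trimethoxybenzene; 2 (Z)-3-methylpent-2-en-4-yn-1-ol
Product: 3 (Z)-3-methyl-5-(2,4,5-trimethoxyphenyl)pent-2-en-4-yn-1-ol
Conditions: Pd(PPh3)2Cl2 (2 mol %), CuI (4 mol %), Et3N, THF, rt
Reagents that add atoms: none
Why: Sonogashira coupling of an aryl iodide runs at room temperature, which should keep the Z enynol from cycloisomerising to a furan, and it does not touch the double-bond geometry that later holds C6 and C9 cis.

Step 2
Reactants: 3 (Z)-3-methyl-5-(2,4,5-trimethoxyphenyl)pent-2-en-4-yn-1-ol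
Product: 4 (Z)-3-methyl-5-(2,4,5-trimethoxyphenyl)pent-2-en-4-yn-1-yl acetate
Conditions: Ac2O, pyridine, DMAP (cat.), CH2Cl2, 0 °C → rt
Reagents that add atoms: acetic anhydride, CC(=O)OC(C)=O
Why: DMAP-catalysed O-acylation of a primary allylic alcohol installs the leaving group that is later returned to the product as the enol ester oxygen.

Step 3
Reactants: 5 2,2,6-trimethylcyclohexanone
Product: 6 2,2,6-trimethylcyclohexanone 2,4,6-triisopropylbenzenesulfonylhydrazone
Conditions: 2,4,6-triisopropylbenzenesulfonyl hydrazide, HCl (cat.), THF, rt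
Reagents that add atoms: 2,4,6-triisopropylbenzenesulfonyl hydrazide, CC(C)c1cc(C(C)C)c(S(=O)(=O)NN)c(C(C)C)c1
Why: Acid-catalysed condensation gives the arenesulfonylhydrazone, and the stereocentre of 5 is irrelevant because it becomes sp2 in step 4.

Step 4
Reactants: 6 2,2,6-trimethylcyclohexanone 2,4,6-triisopropylbenzenesulfonylhydrazone
Product: 8 1,3,3-trimethylcyclohexene, via vinyllithium 7 (not isolated)
Conditions: n-BuLi (2.2 equiv), TMEDA, hexane–THF, −78 → 0 °C; then H2O
Reagents that add atoms: none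
Why: Shapiro reaction, in which the dianion can form only at the single α-methine, loses sulfinate and nitrogen to the vinyllithium, and protonation gives the C5=C10 alkene without positional isomers.

Step 5
Reactants: 4 (Z)-3-methyl-5-(2,4,5-trimethoxyphenyl)pent-2-en-4-yn-1-yl acetate; 8 1,3,3-trimethylcyclohexene
Product: 10 (2,4,5-trimethoxyphenyl)[(1S,4aS,8aS)-2,5,5,8a-tetramethyl-1,4,4a,5,6,7,8,8a-octahydronaphthalen-1-yl]methanone, via enol acetate 9 (not isolated)
Conditions: chiral tert-leucine arylpyrrolidine squaramide hydrogen-bond donor (10 mol %), TMSOTf (20 mol %), 2,6-di-tert-butyl-4-methylpyridine (25 mol %), 8 (4 equiv), toluene–t-BuOMe, −78 → −40 °C; then K2CO3, MeOH, 0 °C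
Reagents that add atoms: none
Why: Proposed new method: TMSOTf ionises the allylic acetate 4 to a 5-aryl-3-methylpent-2-en-4-ynyl cation (tertiary, propargylic and, through its allenyl form, stabilised by the ortho and para methoxy groups) that is held as a contact ion pair by the squaramide-bound anion; C5 of 8 adds to its CH2 terminus (C6), the tertiary C10 cation so formed is captured by the proximal alkyne carbon C9 (the Z double bond holds C6 and C9 cis), and the aryl-stabilised vinyl cation at C11 collapses with acetate to enol acetate 9, so that every cation–acetate collapse before the last is reversible and the silyl Lewis acid is regenerated. The closest known reaction types are the cation–olefin cyclisation that ends on an arylacetylene and delivers an aryl ketone, the acid-mediated trans cyclisation of 2-alkyl-1,3,3-trimethylcyclohexyl cations (monocyclic farnesyl to drimane), and the enantioselective SN1 substitution of propargylic acetates under TMSOTf and chiral squaramide anion-binding catalysis; new is their intermolecular merger on an unactivated alkene. Ring B closes in the 6-exo-dig mode. C5 is set in the first bond formation by the chiral ion pair, which should let 8 reach the CH2 terminus with one enantiotopic face only (the catalyst antipode is chosen for 5S); C10 follows from C5 because C9 attacks the cation in a chair-like arrangement with the C5–C6 bond equatorial and on the face away from the axial C4 methyl group, which gives the trans ring fusion; C9 of 10 is set on methanolysis by protonation of the dienolate on the α-face, away from the angular methyl group (aroyl equatorial). The step needs attack at C6 and not at C8 or C11 (secured by the hindered nucleophile and the unsubstituted terminus), Markovnikov attack through C5 (tertiary cation), and ring closure faster than proton loss from C10 (intramolecular capture by an electron-rich arylalkyne, with the hindered pyridine as proton buffer).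

Step 6
Reactants: 10 (2,4,5-trimethoxyphenyl)[(1S,4aS,8aS)-2,5,5,8a-tetramethyl-1,4,4a,5,6,7,8,8a-octahydronaphthalen-1-yl]methanone
Product: 11 (2,4,5-trimethoxyphenyl)[(1S,2S,4aS,8aS)-2,5,5,8a-tetramethyldecahydronaphthalen-1-yl]methanone
Conditions: H2 (1 atm), Pd/C (10 wt %), EtOAc, rt
Reagents that add atoms: none
Why: Heterogeneous catalytic hydrogenation should add hydrogen to the trisubstituted C7=C8 bond from the α-face, opposite to the axial C10 methyl group, which sets C8 as S (H-8 α, methyl β), while the hindered electron-rich aryl ketone is not reduced in neutral ethyl acetate.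

Step 7
Reactants: 11 (2,4,5-trimethoxyphenyl)[(1S,2S,4aS,8aS)-2,5,5,8a-tetramethyldecahydronaphthalen-1-yl]methanone
Product: 12 (2,4,5-trimethoxyphenyl)[(1S,2S,4aS,8aS)-2,5,5,8a-tetramethyldecahydronaphthalen-1-yl]methanol (both C11 epimers)
Conditions: LiAlH4, THF, 0 °C → reflux; then H2O
Reagents that add atoms: none
Why: Hydride reduction of the hindered ketone with LiAlH4; the new carbinol centre C11 is not controlled and need not be, since it becomes sp2 in step 8.

Step 8
Reactants: 12 (2,4,5-trimethoxyphenyl)[(1S,2S,4aS,8aS)-2,5,5,8a-tetramethyldecahydronaphthalen-1-yl]methanol (both C11 epimers)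
Product: 13 1-{(E)-[(2S,4aS,8aS)-2,5,5,8a-tetramethyloctahydronaphthalen-1(2H)-ylidene]methyl}-2,4,5-trimethoxybenzene
Conditions: p-TsOH·H2O (5 mol %), toluene, 40 °C
Reagents that add atoms: none
Why: Acid-catalysed E1 dehydration through the trimethoxyphenyl-stabilised benzylic cation, which can lose only H-9; under these reversible conditions the E isomer should prevail because the aryl group then lies beside the C8 methine (whose methyl group turns axial) and not beside the quaternary C10.

Step 9
Reactants: 13 1-{(E)-[(2S,4aS,8aS)-2,5,5,8a-tetramethyloctahydronaphthalen-1(2H)-ylidene]methyl}-2,4,5-trimethoxybenzene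
Product: 15 2,3,6-trimethoxy-5-{(E)-[(2S,4aS,8aS)-2,5,5,8a-tetramethyloctahydronaphthalen-1(2H)-ylidene]methyl}benzaldehyde, via aryllithium 14 (not isolated)
Conditions: n-BuLi, TMEDA, THF, −78 → 0 °C; then DMF, −78 °C → rt; H2O
Reagents that add atoms: N,N-dimethylformamide, CN(C)C=O
Why: Directed ortho-lithiation takes place at C5', the position between two methoxy groups (as in 1,2,4-trimethoxybenzene), and formylation of the aryllithium with DMF gives the aldehyde.

Step 10
Reactants: 15 2,3,6-trimethoxy-5-{(E)-[(2S,4aS,8aS)-2,5,5,8a-tetramethyloctahydronaphthalen-1(2H)-ylidene]methyl}benzaldehyde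
Product: 17 3,6-dihydroxy-2-methoxy-5-{(E)-[(2S,4aS,8aS)-2,5,5,8a-tetramethyloctahydronaphthalen-1(2H)-ylidene]methyl}benzaldehyde, via quinone 16 (not isolated)
Conditions: (NH4)2Ce(NO3)6 (2.2 equiv), MeCN–H2O, 0 °C; then Na2S2O4, EtOAc–H2O, rt
Reagents that add atoms: water, O
Why: Oxidative demethylation with (NH4)2Ce(NO3)6 converts only the para-dimethoxy pair (C3', C6') into the p-quinone and leaves the C4' methoxy group, which differentiates the three oxygens, and dithionite reduction then gives the hydroquinone.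

Step 11
Reactants: 17 3,6-dihydroxy-2-methoxy-5-{(E)-[(2S,4aS,8aS)-2,5,5,8a-tetramethyloctahydronaphthalen-1(2H)-ylidene]methyl}benzaldehyde
Product: 18 disodium 3-formyl-2-methoxy-5-{(E)-[(2S,4aS,8aS)-2,5,5,8a-tetramethyloctahydronaphthalen-1(2H)-ylidene]methyl}-1,4-phenylene bis(sulfate)
Conditions: SO3·pyridine (6 equiv), pyridine, 50 °C; then aqueous NaHCO3
Reagents that add atoms: sulfur trioxide–pyridine complex, O=S(=O)([O-])[n+]1ccccc1; sodium hydrogencarbonate, [Na+].OC([O-])=O
Why: O-Sulfation of both free phenols with the sulfur trioxide–pyridine complex, while the C4' oxygen stays masked as its methyl ether.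

Step 12
Reactants: 18 disodium 3-formyl-2-methoxy-5-{(E)-[(2S,4aS,8aS)-2,5,5,8a-tetramethyloctahydronaphthalen-1(2H)-ylidene]methyl}-1,4-phenylene bis(sulfate)
Product: 19 3-formyl-2-hydroxy-5-{(E)-[(2S,4aS,8aS)-2,5,5,8a-tetramethyloctahydronaphthalen-1(2H)-ylidene]methyl}-1,4-phenylene bis(hydrogen sulfate) (CNP0309628.1)
Conditions: MgI2 (4 equiv), MeCN–DMF, 45 °C; then cold 0.1 M HCl (pH 1), C18 extraction, lyophilisation
Reagents that add atoms: none
Why: Chelation of MgI2 between the formyl oxygen and the neighbouring C4' methoxy group should let iodide remove this methyl group selectively (cleavage of aryl methyl ethers ortho to a carbonyl group), sulfate monoester anions being inert to iodide, and cold acid then liberates the free acid.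

**Compound list**
1 | 1-iodo-2,4,5-trimethoxybenzene | COc1cc(OC)c(OC)cc1I | starting material
2 | (Z)-3-methylpent-2-en-4-yn-1-ol | C#C/C(C)=C\CO | starting material
3 | (Z)-3-methyl-5-(2,4,5-trimethoxyphenyl)pent-2-en-4-yn-1-ol | COc1cc(OC)c(OC)cc1C#C/C(C)=C\CO | intermediate
4 | (Z)-3-methyl-5-(2,4,5-trimethoxyphenyl)pent-2-en-4-yn-1-yl acetate | COc1cc(OC)c(OC)cc1C#C/C(C)=C\COC(C)=O | intermediate
5 | 2,2,6-trimethylcyclohexanone (racemic) | CC1CCCC(C)(C)C1=O | starting material
6 | 2,2,6-trimethylcyclohexanone 2,4,6-triisopropylbenzenesulfonylhydrazone | CC1CCCC(C)(C)C1=NNS(=O)(=O)c1c(C(C)C)cc(C(C)C)cc1C(C)C | intermediate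
7 | 2,6,6-trimethylcyclohex-1-en-1-yllithium | [Li]C1=C(C)CCCC1(C)C | intermediate
8 | 1,3,3-trimethylcyclohexene | CC1=CC(C)(C)CCC1 | intermediate
9 | [(4aS,8aS)-2,5,5,8a-tetramethyl-4a,5,6,7,8,8a-hexahydronaphthalen-1(4H)-ylidene](2,4,5-trimethoxyphenyl)methyl acetate (enol acetate, either geometry) | CC1=CC[C@H]2C(C)(C)CCC[C@]2(C)C1=C(OC(C)=O)c1cc(OC)c(OC)cc1OC | intermediate
10 | (2,4,5-trimethoxyphenyl)[(1S,4aS,8aS)-2,5,5,8a-tetramethyl-1,4,4a,5,6,7,8,8a-octahydronaphthalen-1-yl]methanone (H-5 α, H-9 α, C10 methyl β) | CC1=CC[C@H]2C(C)(C)CCC[C@]2(C)[C@H]1C(=O)c1cc(OC)c(OC)cc1OC | intermediate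
11 | (2,4,5-trimethoxyphenyl)[(1S,2S,4aS,8aS)-2,5,5,8a-tetramethyldecahydronaphthalen-1-yl]methanone (C8 methyl β) | C[C@H]1CC[C@H]2C(C)(C)CCC[C@]2(C)[C@H]1C(=O)c1cc(OC)c(OC)cc1OC | intermediate
12 | (2,4,5-trimethoxyphenyl)[(1S,2S,4aS,8aS)-2,5,5,8a-tetramethyldecahydronaphthalen-1-yl]methanol (both C11 epimers) | C[C@H]1CC[C@H]2C(C)(C)CCC[C@]2(C)[C@H]1C(O)c1cc(OC)c(OC)cc1OC | intermediate
13 | 1-{(E)-[(2S,4aS,8aS)-2,5,5,8a-tetramethyloctahydronaphthalen-1(2H)-ylidene]methyl}-2,4,5-trimethoxybenzene | C[C@H]1CC[C@H]2C(C)(C)CCC[C@]2(C)/C1=C/c1cc(OC)c(OC)cc1OC | intermediate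
14 | 2,3,6-trimethoxy-5-{(E)-[(2S,4aS,8aS)-2,5,5,8a-tetramethyloctahydronaphthalen-1(2H)-ylidene]methyl}phenyllithium | C[C@H]1CC[C@H]2C(C)(C)CCC[C@]2(C)/C1=C/c1cc(OC)c(OC)c([Li])c1OC | intermediate
15 | 2,3,6-trimethoxy-5-{(E)-[(2S,4aS,8aS)-2,5,5,8a-tetramethyloctahydronaphthalen-1(2H)-ylidene]methyl}benzaldehyde | C[C@H]1CC[C@H]2C(C)(C)CCC[C@]2(C)/C1=C/c1cc(OC)c(OC)c(C=O)c1OC | intermediate
16 | 2-methoxy-3,6-dioxo-5-{(E)-[(2S,4aS,8aS)-2,5,5,8a-tetramethyloctahydronaphthalen-1(2H)-ylidene]methyl}cyclohexa-1,4-diene-1-carbaldehyde | C[C@H]1CC[C@H]2C(C)(C)CCC[C@]2(C)/C1=C/C1=CC(=O)C(OC)=C(C=O)C1=O | intermediate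
17 | 3,6-dihydroxy-2-methoxy-5-{(E)-[(2S,4aS,8aS)-2,5,5,8a-tetramethyloctahydronaphthalen-1(2H)-ylidene]methyl}benzaldehyde | C[C@H]1CC[C@H]2C(C)(C)CCC[C@]2(C)/C1=C/c1cc(O)c(OC)c(C=O)c1O | intermediate
18 | disodium 3-formyl-2-methoxy-5-{(E)-[(2S,4aS,8aS)-2,5,5,8a-tetramethyloctahydronaphthalen-1(2H)-ylidene]methyl}-1,4-phenylene bis(sulfate) | C[C@H]1CC[C@H]2C(C)(C)CCC[C@]2(C)/C1=C/c1cc(OS(=O)(=O)[O-])c(OC)c(C=O)c1OS(=O)(=O)[O-].[Na+].[Na+] | intermediate
19 | 3-formyl-2-hydroxy-5-{(E)-[(2S,4aS,8aS)-2,5,5,8a-tetramethyloctahydronaphthalen-1(2H)-ylidene]methyl}-1,4-phenylene bis(hydrogen sulfate) | C[C@H]1CC[C@H]2C(C)(C)CCC[C@]2(C)/C1=C/c1cc(OS(=O)(=O)O)c(O)c(C=O)c1OS(=O)(=O)O | target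

**Step count and risks**

Total step count: 12. Longest linear sequence: 10 steps (1 → 3 → 4 → 10 → 11 → 12 → 13 → 15 → 17 → 18 → 19; the branch from 5 through 6 and 8 is equally long).

Steps most likely to fail:

Step 5. Capture of the cation by the hindered alkene may be slower than its capture by the electron-rich arene or alkyne of a second molecule of 4. Proton loss from the C10 cation may outrun ring closure. The chiral ion pair may discriminate the alkene faces poorly, so that enantiomeric purity is low. A fallback on known chemistry sets out from 1 and comes back at 12. Commercial (−)-drimenol is hydrogenated (H2, PtO2, EtOAc) from the α-face to [(1S,2S,4aS,8aS)-2,5,5,8a-tetramethyldecahydronaphthalen-1-yl]methanol F1. Dess–Martin periodinane oxidises this to (1S,2S,4aS,8aS)-2,5,5,8a-tetramethyldecahydronaphthalene-1-carbaldehyde F2. Iodine–lithium exchange on 1 (t-BuLi, THF, −78 °C) gives (2,4,5-trimethoxyphenyl)lithium F3, and its addition to F2 gives 12, which rejoins the route at step 8.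

Step 12. Lewis acid-assisted loss of sulfur trioxide from the aryl sulfates may occur, or the sulfate groups may sequester the magnesium so that the demethylation stalls. A fallback that keeps the sulfates neutral until the end sets out from 17 and comes back at 19. Both phenols are converted with 2,2,2-trichloroethyl chlorosulfate (Et3N, DMAP, THF) into the bis(2,2,2-trichloroethyl sulfate) diester F4. BCl3 (CH2Cl2, −78 °C) then cleaves the C4' methyl ether beside the formyl group to give the phenol diester F5. Zn dust and HCO2NH4 in MeOH remove the trichloroethyl groups to give the bis(ammonium) sulfate salt F6, and cold acidification gives 19.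

Step 10. One-electron oxidation of the electron-rich styrene unit may compete (oxidative cleavage or nitrate addition), the formyl-deactivated ring may oxidise slowly, and the formyl quinone may decompose. A fallback that oxidises before formylating sets out from 13 and comes back at 17. Treatment of 13 with (NH4)2Ce(NO3)6 gives 2-methoxy-5-alkenyl-1,4-benzoquinone F7. Na2S2O4 reduces it to the hydroquinone F8, and MOMCl with i-Pr2NEt gives the bis(methoxymethyl) ether F9. Lithiation with n-BuLi between the C6' methoxymethoxy and C4' methoxy groups, then DMF, gives the aldehyde F10. HCl (cat.) in MeOH at 0 °C removes both methoxymethyl groups to give 17.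

Further compounds
F1 | step 5 | [(1S,2S,4aS,8aS)-2,5,5,8a-tetramethyldecahydronaphthalen-1-yl]methanol | C[C@H]1CC[C@H]2C(C)(C)CCC[C@]2(C)[C@H]1CO
F2 | step 5 | (1S,2S,4aS,8aS)-2,5,5,8a-tetramethyldecahydronaphthalene-1-carbaldehyde | C[C@H]1CC[C@H]2C(C)(C)CCC[C@]2(C)[C@H]1C=O
F3 | step 5 | (2,4,5-trimethoxyphenyl)lithium | [Li]c1cc(OC)c(OC)cc1OC
F4 | step 12 | 3-formyl-2-methoxy-5-{(E)-[(2S,4aS,8aS)-2,5,5,8a-tetramethyloctahydronaphthalen-1(2H)-ylidene]methyl}-1,4-phenylene bis(2,2,2-trichloroethyl) bis(sulfate) | C[C@H]1CC[C@H]2C(C)(C)CCC[C@]2(C)/C1=C/c1cc(OS(=O)(=O)OCC(Cl)(Cl)Cl)c(OC)c(C=O)c1OS(=O)(=O)OCC(Cl)(Cl)Cl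
F5 | step 12 | 3-formyl-2-hydroxy-5-{(E)-[(2S,4aS,8aS)-2,5,5,8a-tetramethyloctahydronaphthalen-1(2H)-ylidene]methyl}-1,4-phenylene bis(2,2,2-trichloroethyl) bis(sulfate) | C[C@H]1CC[C@H]2C(C)(C)CCC[C@]2(C)/C1=C/c1cc(OS(=O)(=O)OCC(Cl)(Cl)Cl)c(O)c(C=O)c1OS(=O)(=O)OCC(Cl)(Cl)Cl
F6 | step 12 | diammonium 3-formyl-2-hydroxy-5-{(E)-[(2S,4aS,8aS)-2,5,5,8a-tetramethyloctahydronaphthalen-1(2H)-ylidene]methyl}-1,4-phenylene bis(sulfate) | C[C@H]1CC[C@H]2C(C)(C)CCC[C@]2(C)/C1=C/c1cc(OS(=O)(=O)[O-])c(O)c(C=O)c1OS(=O)(=O)[O-].[NH4+].[NH4+]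
F7 | step 10 | 2-methoxy-5-{(E)-[(2S,4aS,8aS)-2,5,5,8a-tetramethyloctahydronaphthalen-1(2H)-ylidene]methyl}cyclohexa-2,5-diene-1,4-dione | C[C@H]1CC[C@H]2C(C)(C)CCC[C@]2(C)/C1=C/C1=CC(=O)C(OC)=CC1=O
F8 | step 10 | 2-methoxy-5-{(E)-[(2S,4aS,8aS)-2,5,5,8a-tetramethyloctahydronaphthalen-1(2H)-ylidene]methyl}benzene-1,4-diol | C[C@H]1CC[C@H]2C(C)(C)CCC[C@]2(C)/C1=C/c1cc(O)c(OC)cc1O
F9 | step 10 | 1-methoxy-2,5-bis(methoxymethoxy)-4-{(E)-[(2S,4aS,8aS)-2,5,5,8a-tetramethyloctahydronaphthalen-1(2H)-ylidene]methyl}benzene | C[C@H]1CC[C@H]2C(C)(C)CCC[C@]2(C)/C1=C/c1cc(OCOC)c(OC)cc1OCOC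
F10 | step 10 | 2-methoxy-3,6-bis(methoxymethoxy)-5-{(E)-[(2S,4aS,8aS)-2,5,5,8a-tetramethyloctahydronaphthalen-1(2H)-ylidene]methyl}benzaldehyde | C[C@H]1CC[C@H]2C(C)(C)CCC[C@]2(C)/C1=C/c1cc(OCOC)c(OC)c(C=O)c1OCOC
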